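**Retrosynthetic overview**

1. Target 12 comes from triether 11 by BCl3 cleavage of three aryl isopropyl ethers; the single methyl ether is carried unchanged from the first step of the ring A branch.
2. Ring B of 11 comes from the 1,4-dihydrobenzoic acid 10 by oxidative decarboxylation; ring B is carried partly saturated and aromatized late, and its carboxyl group is a traceless activating group.
3. Acid 10 comes from acid 3 and bromide 8 by Birch reductive alkylation, which makes the bond between the terminal chain CH2 and ring B carbon C5. The enabling feature is that in ring B the chain-bearing carbon C5 is meta to both oxygen-bearing carbons C1 and C3. This is the pattern a 3,5-dialkoxybenzoate gives on Birch reduction: C1 and C3 stay sp2 as enol ethers, C2 becomes CH2, and C5 becomes the carboxylate-stabilised carbanion.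
4. Bromide 8 comes from aryl bromide 5 and 1,14-dibromotetradecane 6 by copper-catalysed aryl Grignard coupling; 5 comes from 3-bromo-5-methoxyphenol and 3 from methyl 3,5-dihydroxybenzoate.
5. Ring order: no ring is built. Ring A is bought aromatic and never altered; ring B is bought aromatic, dearomatized in step 5 and re-aromatized in step 6.

Key step: step 5

Remark on the chemistry: the target has no stereocentre and no stereogenic double bond, so no step has to control configuration; compounds 1, 4 and 6 are taken as purchasable.

**Route**

Step 1
Reactants: 1 methyl 3,5-dihydroxybenzoate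
Product: 2 methyl 3,5-diisopropoxybenzoate
Conditions: 2-bromopropane (3 equiv), K2CO3, DMF, 60 °C
Reagents that add atoms: 2-bromopropane, CC(C)Br
Why: Williamson etherification of both phenoxides; isopropyl is chosen because it should survive the dissolving-metal and oxidative steps and can later be removed by BCl3 without touching a methyl ether.

Step 2
Reactants: 2 methyl 3,5-diisopropoxybenzoate
Product: 3 3,5-diisopropoxybenzoic acid
Conditions: NaOH, MeOH/H2O, reflux; then aq HCl
Reagents that add atoms: sodium hydroxide, [Na+].[OH-]
Why: ester saponification by hydroxide at the acyl carbon, with the aryl isopropyl ethers inert to base.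

Step 3
Reactants: 4 3-bromo-5-methoxyphenol
Product: 5 1-bromo-3-isopropoxy-5-methoxybenzene
Conditions: 2-bromopropane (1.5 equiv), K2CO3, DMF, 60 °C
Reagents that add atoms: 2-bromopropane, CC(C)Br
Why: Williamson etherification, which fixes at the outset the difference in ring A between the methyl ether that stays and the hydroxyl that is freed at the end.

Step 4
Reactants: 5 1-bromo-3-isopropoxy-5-methoxybenzene; 6 1,14-dibromotetradecane
Product: 8 1-(14-bromotetradecyl)-3-isopropoxy-5-methoxybenzene, via arylmagnesium bromide 7 (not isolated)
Conditions: Mg, THF, reflux; then added to 6 (3 equiv), Li2CuCl4 (3 mol %), THF, −10 °C to rt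
Reagents that add atoms: none
Why: Kochi-type copper-catalysed coupling of an aryl Grignard reagent with a primary alkyl bromide, with the excess of dibromide 6 favouring substitution at one chain end only and the surplus 6 recovered by chromatography.

Step 5
Reactants: 3 3,5-diisopropoxybenzoic acid; 8 1-(14-bromotetradecyl)-3-isopropoxy-5-methoxybenzene
Product: 10 1-[14-(3-isopropoxy-5-methoxyphenyl)tetradecyl]-3,5-diisopropoxycyclohexa-2,5-diene-1-carboxylic acid, via dilithium dienediolate 9 (not isolated)
Conditions: 3 (1.2 equiv), Li (3 equiv per 3), NH3(l)/THF, −78 °C; then 8 in THF, −78 to −33 °C; NH4Cl; cold aq NaH2PO4 (pH 5)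
Reagents that add atoms: none
Why: Lithium first removes the acid proton and then transfers two electrons to the benzoate; the radical anion is protonated by ammonia at C4 (the carbon between the two alkoxy-bearing carbons, para to the carboxylate) and the second electron gives the cross-conjugated dienediolate 9, whose nucleophilic carbon C1 attacks the primary bromide 8 in an SN2 reaction to make the CH2–C1 bond and a quaternary carbon. The closest known reaction is the Birch reductive alkylation of benzoic acids, which is established for 3,5-dimethoxybenzoic acid with primary alkyl halides as an entry to 5-alkylresorcinol ethers. No ring is closed and no stereocentre arises, because C1 of 10 carries two identical ring arms. The regiochemistry of reduction is secured by the substituents acting together: the carboxylate ends on an sp3 carbon and both isopropoxy groups on sp2 carbons, so only the required 1,4-dihydro isomer is open, and alkylation at C1 instead of C3 or C5 follows from the charge being held next to the carboxylate while the alkoxy groups disfavour charge on their own carbons. Ring A of 8 should survive because all lithium is consumed before 8 is added and an alkyl dialkoxybenzene is not reduced without an added alcohol; the carboxyl group that makes C1 nucleophilic is removed in step 6.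

Step 6
Reactants: 10 1-[14-(3-isopropoxy-5-methoxyphenyl)tetradecyl]-3,5-diisopropoxycyclohexa-2,5-diene-1-carboxylic acid
Product: 11 1-(3,5-diisopropoxyphenyl)-14-(3-isopropoxy-5-methoxyphenyl)tetradecane
Conditions: Pb(OAc)4 (1.1 equiv), pyridine, benzene, 0 °C to rt
Reagents that add atoms: none
Why: oxidative decarboxylation of a 1-alkylcyclohexa-2,5-diene-1-carboxylic acid by tetravalent lead, in which loss of CO2 from the lead carboxylate leaves a doubly allylic cyclohexadienyl intermediate that gives up the C4 hydrogen to become aromatic, while pyridine buffers the acetic acid so the enol ethers are not hydrolysed first.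

Step 7
Reactants: 11 1-(3,5-diisopropoxyphenyl)-14-(3-isopropoxy-5-methoxyphenyl)tetradecane
Product: 12 5-[14-(3-hydroxy-5-methoxyphenyl)tetradecyl]benzene-1,3-diol (target)
Conditions: BCl3 (1 M in CH2Cl2, 6 equiv), CH2Cl2, −78 to 0 °C; then H2O
Reagents that add atoms: none
Why: Lewis-acid ether dealkylation in which BCl3 coordinates the ether oxygen and the secondary isopropyl–oxygen bond ionises, a path not open to the aryl methyl ether, so the three isopropyl groups should be removed while the methoxy group stays.

**Compound list**

1 | methyl 3,5-dihydroxybenzoate | COC(=O)c1cc(O)cc(O)c1 | starting material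
2 | methyl 3,5-diisopropoxybenzoate | COC(=O)c1cc(OC(C)C)cc(OC(C)C)c1 | intermediate
3 | 3,5-diisopropoxybenzoic acid | OC(=O)c1cc(OC(C)C)cc(OC(C)C)c1 | intermediate
4 | 3-bromo-5-methoxyphenol | COc1cc(O)cc(Br)c1 | starting material
5 | 1-bromo-3-isopropoxy-5-methoxybenzene | COc1cc(OC(C)C)cc(Br)c1 | intermediate
6 | 1,14-dibromotetradecane | BrCCCCCCCCCCCCCCBr | starting material
7 | (3-isopropoxy-5-methoxyphenyl)magnesium bromide, not isolated | COc1cc(OC(C)C)cc([Mg]Br)c1 | intermediate
8 | 1-(14-bromotetradecyl)-3-isopropoxy-5-methoxybenzene | COc1cc(OC(C)C)cc(CCCCCCCCCCCCCCBr)c1 | intermediate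
9 | dilithium dienediolate of 1,4-dihydro-3,5-diisopropoxybenzoic acid, not isolated | [Li+].[Li+].[O-]C([O-])=C1C=C(OC(C)C)CC(OC(C)C)=C1 | intermediate
10 | 1-[14-(3-isopropoxy-5-methoxyphenyl)tetradecyl]-3,5-diisopropoxycyclohexa-2,5-diene-1-carboxylic acid (achiral) | COc1cc(OC(C)C)cc(CCCCCCCCCCCCCCC2(C(=O)O)C=C(OC(C)C)CC(OC(C)C)=C2)c1 | intermediate
11 | 1-(3,5-diisopropoxyphenyl)-14-(3-isopropoxy-5-methoxyphenyl)tetradecane | COc1cc(OC(C)C)cc(CCCCCCCCCCCCCCc2cc(OC(C)C)cc(OC(C)C)c2)c1 | intermediate
12 | 5-[14-(3-hydroxy-5-methoxyphenyl)tetradecyl]benzene-1,3-diol | COc1cc(O)cc(CCCCCCCCCCCCCCc2cc(O)cc(O)c2)c1 | target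

**Step count and risks**

Total step count: 7. Longest linear sequence: 5 steps (1 → 2 → 3 → 10 → 11 → 12, or equally 4 → 5 → 8 → 10 → 11 → 12).

Steps most likely to fail:

Step 5. The lipophilic bromide may precipitate from the cold ammonia medium so that alkylation stalls and the dienediolate is only protonated on quench. The LiNH2 formed during reduction may also consume the bromide by substitution or elimination, and any lithium left over would reduce the carbon–bromine bond or cleave an alkoxy group. The fallback sets out from bromide 8 and makes the same bond by direct cross-coupling. Purchased 5-bromobenzene-1,3-diol (Oc1cc(O)cc(Br)c1) would be etherified under the conditions of step 1 to 1-bromo-3,5-diisopropoxybenzene F1. This would be converted with Mg in THF into (3,5-diisopropoxyphenyl)magnesium bromide F2 and coupled with 8 under Li2CuCl4 catalysis as in step 4. This should give triether 11 directly, where the fallback rejoins the route, bypassing 10 and step 6.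

Step 6. Attack of the lead oxidant on the electron-rich enol ether double bonds, or acid-promoted enol ether hydrolysis before ring B has aromatized, may compete with decarboxylation. The fallback sets out from acid 10 and replaces the oxidation by a redox-neutral decarbonylative aromatization. Treatment with 1-chloro-N,N,2-trimethylprop-1-en-1-amine and 2,6-lutidine in CH2Cl2 at 0 °C should give 1-[14-(3-isopropoxy-5-methoxyphenyl)tetradecyl]-3,5-diisopropoxycyclohexa-2,5-diene-1-carbonyl chloride F3. On warming to room temperature its acylium ion should lose carbon monoxide, and the resulting cyclohexadienyl cation should lose a proton to the base. This rejoins the route at triether 11.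

Step 4. Coupling at both ends of the dibromide and homocoupling of the Grignard reagent may erode the yield of the mono-coupled bromide. The fallback sets out from arylmagnesium bromide 7 (made from 5 as in step 4) and uses a chain with two different ends. Purchased tetradecane-1,14-diol (OCCCCCCCCCCCCCCO) would be monobrominated with 48% aq HBr in refluxing toluene to 14-bromotetradecan-1-ol F4. After deprotonation in the flask with one equivalent of MeMgCl, F4 would be coupled with 7 under Li2CuCl4 catalysis to give 14-(3-isopropoxy-5-methoxyphenyl)tetradecan-1-ol F5. An Appel reaction (CBr4, PPh3, CH2Cl2, 0 °C) would then give bromide 8, where the fallback rejoins the route.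

**Further compounds**

F1 | step 5 | 1-bromo-3,5-diisopropoxybenzene | CC(C)Oc1cc(Br)cc(OC(C)C)c1
F2 | step 5 | (3,5-diisopropoxyphenyl)magnesium bromide | CC(C)Oc1cc([Mg]Br)cc(OC(C)C)c1
F3 | step 6 | 1-[14-(3-isopropoxy-5-methoxyphenyl)tetradecyl]-3,5-diisopropoxycyclohexa-2,5-diene-1-carbonyl chloride | COc1cc(OC(C)C)cc(CCCCCCCCCCCCCCC2(C(Cl)=O)C=C(OC(C)C)CC(OC(C)C)=C2)c1
F4 | step 4 | 14-bromotetradecan-1-ol | OCCCCCCCCCCCCCCBr
F5 | step 4 | 14-(3-isopropoxy-5-methoxyphenyl)tetradecan-1-ol | COc1cc(OC(C)C)cc(CCCCCCCCCCCCCCO)c1
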